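## Analysis of the target

Germacrane numbering is used: ring carbons C1–C10, C11 (lactone α-carbon), C12 (lactone carbonyl), C13 (exocyclic methylene), C14 (methyl on C10), C15 (oxygenated carbon on C4).

- The target 29 is a heliangolide-type germacranolide: a cyclodeca-1(10),4-diene trans-fused across C7–C8 to an α-methylene-γ-butyrolactone (12,8-olide). The C6 hydroxyl is free and C15 is esterified.
- Both ring olefins are trisubstituted. C1=C10 is E. C4=C5 is ring-cis, with C3 and C6 on the same side; its descriptor is E only because C15 carries oxygen.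
- The three stereocentres are contiguous: C6 (R), C7 (S), C8 (S). H7 and H8 are trans on the lactone. With C5–C6–C7–C11 drawn as a zigzag, the C6 hydroxyl is anti to C8.
- The C15 ester is (Z)-2-(hydroxymethyl)but-2-enoate, an angelate-type acid that isomerises to the E form when its carbonyl is activated.
- Sensitive groups: the exo-methylene lactone (Michael acceptor), the 1,5-diene (Cope and acid-induced transannular reactions), the 6-OH next to the 8-O lactone (translactonisation under base), and two primary allylic C–O bonds.
- The feature that invites the key move is the array HO–C6–C7(–C8–O)–C11(=C13)–C12, a 3-(1-hydroxyalkyl)-2-methylidene-butan-4-olide. Its C6–C7 bond is the retron of a γ-selective carbonyl allylation by a 3-(metallomethyl)but-2-en-4-olide, and the same bond lies in the ten-membered ring.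
- The difficulty is a strained medium ring with two olefins of defined geometry, a stereotriad on a flexible ring, and four oxygen functions to tell apart.

## Retrosynthetic reasoning

**29 ⇒ 28.** Only the silyl ether on the side-chain hydroxyl is removed at the end. It is needed because that hydroxyl would otherwise compete in the acylation of C8–OH; fluoride under buffered acidic conditions avoids base.

**28 ⇒ 26 (key disconnection, C6–C7).** This bond is cut because it belongs to the ten-membered ring and also joins two of the three stereocentres. The precursor 26 is acyclic apart from a butenolide and has one stereocentre (C8). Forward, a chromium-mediated allylation must close the carbocycle, set C6 and C7, and convert the 3-(bromomethyl)butenolide into the α-methylene lactone by allylic transposition. The lactone C–O bond at C8 already exists in 26, so the lactone cannot end up on C6.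

**26 ⇒ 25 ⇒ 24.** The butenolide C7=C11 bond is cut by metathesis and the C8–O–C12 bond by acylation. This leads back to the vinyl carbinol 24, whose only hydroxyl is the C8–OH. The allylic bromide is thus introduced with its three carbons in one reagent and is never carried through organometallic steps.

**24 ⇒ 23 ⇒ 21 + 9 (C3–C4).** The sp3–sp2 bond between the homoallylic carbon C3 and the olefinic carbon C4 is cut. Forward, a palladium-catalysed coupling of the alkylzinc 22 (from iodide 21) with alkenyl iodide 9 proceeds with retention, so the ring-cis geometry of C4=C5 is decided by the geometry of 9. C6 travels as an acetal and C8–OH as a triethylsilyl ether; one acidic step frees both and gives 24.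

**9 ⇒ 8 + 5, and 8 ⇒ 7 ⇒ 6.** The C15–O ester bond is made by alkylating the carboxylate of 5 with the activated alcohol 8, so the acid carbonyl is never activated. The iodoalkene geometry comes from α-iodination of the E-enal 6: the aldehyde carbon (the later C15) stays trans to the acetal carbon (C6), and iodine (the later C3) sits cis to it. C15 and C6 are differentiated from the start as aldehyde and acetal.

**5 ⇒ 4 ⇒ 3 ⇒ 1.** The Z acid is traced to ynoate 1. A syn hydroalumination followed by trapping with a C1 electrophile fixes the ester cis to the methyl group.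

**21 ⇒ 20 ⇒ 17 ⇒ 16 ⇒ 13 ⇒ 10 + 11.** The E-trisubstituted C1=C10 olefin is cut back to the terminal alkyne 17: a syn methyl-metalation sets the geometry and a two-carbon epoxide electrophile supplies C2–C3. The C8 carbinol comes from the chiral pool: alkynylation of 10 by 11, then one-carbon homologation of the derived epoxide 14 to the vinyl carbinol.

## Alternatives that were turned down

**Alternative 1: ring-closing metathesis at C1=C10 (the textbook cut).**
- Disconnection: the C1=C10 double bond, with the stereotriad and the α-methylene lactone already present in the seco-diene A1.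
- Forward key step: ruthenium-carbene ring closure between the monosubstituted C1 olefin and the 1,1-disubstituted C10 olefin of A1.
- Turned down because a trisubstituted olefin must form inside a strained ten-membered ring, where dimerisation competes and the E geometry is not under control. The exo-methylene of the lactone is a third reactive olefin. The step forms no stereocentre, so C6, C7 and C8 would each need separate chemistry before it; the route is longer and its risk is not repaid.

**Alternative 2: anionic oxy-Cope ring expansion (C8–C9 bond).**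
- Disconnection: the C8–C9 bond, leading back to the 1,2-dialkenylcyclohexenol A2.
- Forward key step: [3,3] rearrangement of the alkoxide of A2 to the cyclodecadienone A3. This delivers the ring-cis C4=C5 bond from the cyclohexene and the E C1=C10 bond from a chair transition state.
- Turned down because A3 has no stereocentre, no oxygen at C8 and none of C11–C13. C7 would have to be alkylated, C8 oxidised and C6 reduced on a flexible ring under substrate control, in racemic form unless a resolution is added. The lactone annulation alone would cost more steps than the whole sequence from 21 and 9 to 28.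

**Alternative 3: closure of C2–C3 by intramolecular allylic alkylation.**
- Disconnection: the bis-allylic C2–C3 bond, with the stereotriad made first by an intermolecular allylation, giving the sulfone and allylic chloride A4.
- Forward key step: deprotonation of A4 next to the sulfone and ring closure by displacement of the allylic chloride, followed by reductive desulfonylation.
- Turned down because the strong base meets an α-methylene lactone with an acidic C7–H and two esters, so the lactone olefin would have to be masked and unmasked. The desulfonylation would also threaten the allylic C15–O and C6–O bonds. The closure sets no stereocentre and the α/γ selectivity of the allyl sulfone anion is uncertain.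

Key step: step 16

Remark: metal alkoxides and carboxylates that are only the salt form of a product before aqueous work-up are not counted as separate compounds.

## Route

**Side-chain acid (steps 1–3)**

Step 1
Reactants: 1 methyl but-2-ynoate
Product: 3 methyl (2Z)-2-(hydroxymethyl)but-2-enoate, via vinylalane 2 (not isolated)
Conditions: i-Bu2AlH, NMO, THF, 0 °C; then 1; then HCHO (gas), 0 °C → rt
Reagents that add atoms: formaldehyde, C=O
Why: Syn hydroalumination of the ynoate by the i-Bu2AlH–NMO complex places Al on C2 cis to H3; the α-alumino enoate should add to formaldehyde with retention (vinylalumination), so the ester ends cis to the methyl group (Z).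

Step 2
Reactants: 3 methyl (2Z)-2-(hydroxymethyl)but-2-enoate
Product: 4 methyl (2Z)-2-{[(tert-butyldimethylsilyl)oxy]methyl}but-2-enoate
Conditions: TBSCl, imidazole, DMF, 0 °C → rt
Reagents that add atoms: tert-butyldimethylsilyl chloride, CC(C)(C)[Si](C)(C)Cl
Why: Standard silylation of a primary allylic alcohol; the olefin geometry is not touched.

Step 3
Reactants: 4 methyl (2Z)-2-{[(tert-butyldimethylsilyl)oxy]methyl}but-2-enoate
Product: 5 (2Z)-2-{[(tert-butyldimethylsilyl)oxy]methyl}but-2-enoic acid
Conditions: LiOH·H2O, THF–H2O, rt; then 1 M HCl to pH 4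
Reagents that add atoms: lithium hydroxide, [Li+].[OH-]
Why: Saponification by acyl–oxygen cleavage at room temperature; no conjugate addition–elimination path is open at this temperature, so the Z geometry and the silyl ether should survive.

**C4–C6/C15 alkenyl iodide (steps 4–6)**

Step 4
Reactants: 6 (2E)-4,4-dimethoxybut-2-enal
Product: 7 (2Z)-2-iodo-4,4-dimethoxybut-2-enal
Conditions: I2, K2CO3, DMAP (cat.), THF–H2O (1:1), rt
Reagents that add atoms: iodine, II
Why: Amine-catalysed α-iodination of an enal (conjugate addition of DMAP, iodination of the enolate, E1cB loss of DMAP); the aldehyde stays trans to the acetal carbon, so iodine ends cis to it, which is the geometry later needed for C3 cis to C6.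

Step 5
Reactants: 7 (2Z)-2-iodo-4,4-dimethoxybut-2-enal
Product: 8 (2Z)-2-iodo-4,4-dimethoxybut-2-en-1-ol
Conditions: NaBH4, CeCl3·7H2O, MeOH, −20 °C
Reagents that add atoms: none
Why: Luche 1,2-reduction of the aldehyde; the C–I bond and the olefin geometry are untouched and the dimethyl acetal is degenerate in methanol.

Step 6
Reactants: 8 (2Z)-2-iodo-4,4-dimethoxybut-2-en-1-ol; 5 (2Z)-2-{[(tert-butyldimethylsilyl)oxy]methyl}but-2-enoic acid
Product: 9 (2Z)-2-iodo-4,4-dimethoxybut-2-en-1-yl (2Z)-2-{[(tert-butyldimethylsilyl)oxy]methyl}but-2-enoate
Conditions: PPh3, DIAD, THF, 0 °C → rt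
Reagents that add atoms: none
Why: Mitsunobu esterification: the carboxylate displaces the activated primary allylic oxygen at C15 (SN2), so the acid carbonyl is never activated and the angelate-type Z geometry cannot isomerise.

**C1–C3/C7–C10 alkyl iodide (steps 7–11)**

Step 7
Reactants: 10 (2S)-2-(chloromethyl)oxirane; 11 ethynyl(trimethyl)silane
Product: 13 (2S)-1-chloro-5-(trimethylsilyl)pent-4-yn-2-ol, via lithium acetylide 12 (not isolated)
Conditions: 11, n-BuLi, THF, −78 °C; then BF3·OEt2, 10, −78 °C
Reagents that add atoms: none
Why: BF3-mediated alkynylation of the epoxide at its terminal CH2; no bond to the stereocentre (the later C8) is broken and the chloride is kept.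

Step 8
Reactants: 13 (2S)-1-chloro-5-(trimethylsilyl)pent-4-yn-2-ol
Product: 16 (3S)-hex-1-en-5-yn-3-ol, via epoxide 14 (not isolated), via silylated enynol 15 (not isolated)
Conditions: Me3SI, n-BuLi, THF, −10 °C → rt; then K2CO3, MeOH, rt
Reagents that add atoms: trimethylsulfonium iodide, C[S+](C)C.[I-]
Why: Base closes the chlorohydrin to the terminal epoxide, dimethylsulfonium methylide opens it at CH2 and the betaine loses Me2S to give the one-carbon-homologated allylic alcohol; methanolysis then removes the alkynyl silyl group, and C8 keeps its configuration throughout.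

Step 9
Reactants: 16 (3S)-hex-1-en-5-yn-3-ol
Product: 17 (3S)-3-[(triethylsilyl)oxy]hex-1-en-5-yne
Conditions: TESCl, imidazole, CH2Cl2, 0 °C
Reagents that add atoms: chlorotriethylsilane, CC[Si](Cl)(CC)CC
Why: Standard silylation; the triethylsilyl ether is needed only to keep the hydroxyl from quenching the zinc reagent of step 12 and is chosen to fall off with the acetal in step 13.

Step 10
Reactants: 17 (3S)-3-[(triethylsilyl)oxy]hex-1-en-5-yne
Product: 20 (3E,6S)-4-methyl-6-[(triethylsilyl)oxy]octa-3,7-dien-1-ol, via alkenylalane 18 (not isolated), via lithium alkenylaluminate 19 (not isolated)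
Conditions: Me3Al, Cp2ZrCl2 (0.25 equiv), CH2Cl2, 0 °C → rt; volatiles removed; n-BuLi, THF, −78 °C; ethylene oxide, −78 → 0 °C
Reagents that add atoms: trimethylaluminium, C[Al](C)C; ethylene oxide, C1CO1
Why: Negishi zirconium-catalysed carboalumination adds methyl and aluminium syn across the terminal alkyne (methyl to the internal carbon), which fixes the E geometry of C1=C10; the aluminate opens the epoxide with retention at the alkenyl carbon, and the terminal alkene reacts far more slowly than the alkyne.

Step 11
Reactants: 20 (3E,6S)-4-methyl-6-[(triethylsilyl)oxy]octa-3,7-dien-1-ol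
Product: 21 (3S,5E)-8-iodo-5-methyl-3-[(triethylsilyl)oxy]octa-1,5-diene
Conditions: I2, PPh3, imidazole, CH2Cl2, 0 °C
Reagents that add atoms: iodine, II
Why: Appel-type iodination of a primary alcohol under buffered conditions that spare the silyl ether and both olefins.

**Fragment union and endgame (steps 12–17)**

Step 12
Reactants: 21 (3S,5E)-8-iodo-5-methyl-3-[(triethylsilyl)oxy]octa-1,5-diene; 9 (2Z)-2-iodo-4,4-dimethoxybut-2-en-1-yl (2Z)-2-{[(tert-butyldimethylsilyl)oxy]methyl}but-2-enoate
Product: 23 [(2E,6E,9S)-1,1-dimethoxy-7-methyl-9-[(triethylsilyl)oxy]undeca-2,6,10-trien-3-yl]methyl (2Z)-2-{[(tert-butyldimethylsilyl)oxy]methyl}but-2-enoate, via alkylzinc iodide 22 (not isolated)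
Conditions: Zn, LiCl, THF, 40 °C; then 9, Pd(dppf)Cl2 (5 mol %), THF–NMP, rt
Reagents that add atoms: none
Why: Zinc inserts into the primary C–I bond and Negishi sp3–sp2 coupling replaces the alkenyl iodine with retention, so C3 ends cis to C6; oxidative addition into the C–I bond should be much faster than ionisation of the allylic ester.

Step 13
Reactants: 23 coupled acetal (as named in step 12)
Product: 24 [(2E,6E,9S)-9-hydroxy-7-methyl-1-oxoundeca-2,6,10-trien-3-yl]methyl (2Z)-2-{[(tert-butyldimethylsilyl)oxy]methyl}but-2-enoate
Conditions: AcOH–THF–H2O (3:1:1), rt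
Reagents that add atoms: water, O
Why: Aqueous acetic acid hydrolyses the allylic dimethyl acetal and the secondary triethylsilyl ether, both far more labile than the primary tert-butyldimethylsilyl ether; no amine or strong acid is present that could isomerise the enal.

Step 14
Reactants: 24 hydroxy enal (as named in step 13)
Product: 25 (3S,5E,9E)-9-[({(2Z)-2-{[(tert-butyldimethylsilyl)oxy]methyl}but-2-enoyl}oxy)methyl]-5-methyl-11-oxoundeca-1,5,9-trien-3-yl 2-(bromomethyl)prop-2-enoate
Conditions: 2-(bromomethyl)acrylic acid, (COCl)2, DMF (cat.), CH2Cl2, 0 °C → rt, evaporation; then 24, 2,6-lutidine, CH2Cl2, −20 → 0 °C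
Reagents that add atoms: 2-(bromomethyl)acrylic acid, C=C(CBr)C(=O)O (activated in the flask as its acid chloride)
Why: Acylation of the only hydroxyl by an acid chloride with a hindered base that does not quaternise with the allylic bromide; the C8 configuration is retained.

Step 15
Reactants: 25 bromomethylacrylate (as named in step 14)
Product: 26 [(2E,6E)-8-[(2S)-4-(bromomethyl)-5-oxo-2,5-dihydrofuran-2-yl]-7-methyl-1-oxoocta-2,6-dien-3-yl]methyl (2Z)-2-{[(tert-butyldimethylsilyl)oxy]methyl}but-2-enoate
Conditions: second-generation Grubbs catalyst (10 mol %), toluene (5 mM), 70 °C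
Reagents that add atoms: none
Why: Ring-closing metathesis of an acrylate of a secondary allylic alcohol to a but-2-enolide: the carbene forms at the vinyl group and closes the five-membered ring onto the 1,1-disubstituted acrylate, while the trisubstituted and electron-poor olefins stay out.

Step 16
Reactants: 26 aldehyde-tethered 3-(bromomethyl)butenolide (as named in step 15)
Product: 28 [(3aS,4R,5E,9E,11aS)-4-hydroxy-10-methyl-3-methylidene-2-oxo-2,3,3a,4,7,8,11,11a-octahydrocyclodeca[b]furan-6-yl]methyl (2Z)-2-{[(tert-butyldimethylsilyl)oxy]methyl}but-2-enoate, via allylchromium dichloride 27 (not isolated)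
Conditions: CrCl2 (10 equiv), THF, rt, slow addition of 26 to about 2 mM; aqueous NH4Cl work-up
Reagents that add atoms: none
Why: Two equivalents of CrCl2 reduce the allylic C13–Br bond to the allylchromium species 27 of trivalent chromium (Nozaki–Hiyama–Kishi allylation); the aldehyde oxygen binds chromium and C6–C7 forms through a six-membered chair transition state with allylic transposition, which moves the double bond from C7=C11 to C11=C13 and so unveils the α-methylene lactone. The closest known reactions are chromium-mediated additions of 3-(bromomethyl)furan-2(5H)-ones to enals and the macrocyclising Nozaki–Hiyama–Kishi allylations of 2-(bromomethyl)acrylates that close germacranolide and cembranolide rings. The ten-membered carbocycle closes in a 10-exo-trig mode onto the aldehyde carbon; the lactone ring is carried in and not formed here. C7 is controlled by C8: the new bond should form on the butenolide face opposite the C9 branch, which gives the trans H7/H8 ring fusion. C6 is controlled by the fixed geometry of the nucleophile: the butenolide holds C8 trans to the C13H2–Cr group (an E γ-substituted allyl metal), so with C5 pseudo-equatorial the chair should deliver the anti adduct (6R) with H6 and H7 antiperiplanar, as in the target. The step needs γ- and not α-attack (secured by the closed transition state), ring closure and not oligomerisation (secured by high dilution), and chemoselectivity (divalent chromium leaves the allylic ester, the enoate and the silyl ether alone). The ring-cis C4=C5 bond of the enal and the E C1=C10 bond turn the chain so that C6 can reach C7.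

Step 17
Reactants: 28 silyl ether of the target (as named in step 16)
Product: 29 [(3aS,4R,5E,9E,11aS)-4-hydroxy-10-methyl-3-methylidene-2-oxo-2,3,3a,4,7,8,11,11a-octahydrocyclodeca[b]furan-6-yl]methyl (2Z)-2-(hydroxymethyl)but-2-enoate
Conditions: HF·pyridine, pyridine, THF, 0 °C → rt
Reagents that add atoms: none
Why: Fluoride cleaves the primary silyl ether under buffered acidic conditions; without base there should be no translactonisation to C6, no conjugate addition to the methylene lactone and no Z to E isomerisation of the side chain.

## Compound list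

1 | methyl but-2-ynoate | CC#CC(=O)OC | starting material
2 | methyl (2E)-2-[bis(2-methylpropyl)alumanyl]but-2-enoate (ester cis to the C4 methyl) | C/C=C(/[Al](CC(C)C)CC(C)C)C(=O)OC | intermediate (not isolated)
3 | methyl (2Z)-2-(hydroxymethyl)but-2-enoate | C/C=C(/CO)C(=O)OC | intermediate
4 | methyl (2Z)-2-{[(tert-butyldimethylsilyl)oxy]methyl}but-2-enoate | C/C=C(/CO[Si](C)(C)C(C)(C)C)C(=O)OC | intermediate
5 | (2Z)-2-{[(tert-butyldimethylsilyl)oxy]methyl}but-2-enoic acid | C/C=C(/CO[Si](C)(C)C(C)(C)C)C(=O)O | intermediate
6 | (2E)-4,4-dimethoxybut-2-enal | COC(OC)/C=C/C=O | starting material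
7 | (2Z)-2-iodo-4,4-dimethoxybut-2-enal | COC(OC)/C=C(I)/C=O | intermediate
8 | (2Z)-2-iodo-4,4-dimethoxybut-2-en-1-ol | COC(OC)/C=C(I)/CO | intermediate
9 | (2Z)-2-iodo-4,4-dimethoxybut-2-en-1-yl (2Z)-2-{[(tert-butyldimethylsilyl)oxy]methyl}but-2-enoate | COC(OC)/C=C(I)/COC(=O)/C(=C\C)CO[Si](C)(C)C(C)(C)C | intermediate
10 | (2S)-2-(chloromethyl)oxirane ((S)-epichlorohydrin) | ClC[C@@H]1CO1 | starting material
11 | ethynyl(trimethyl)silane | C#C[Si](C)(C)C | starting material
12 | lithium (trimethylsilyl)acetylide | [Li]C#C[Si](C)(C)C | intermediate (not isolated)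
13 | (2S)-1-chloro-5-(trimethylsilyl)pent-4-yn-2-ol | O[C@H](CCl)CC#C[Si](C)(C)C | intermediate
14 | (2S)-2-[3-(trimethylsilyl)prop-2-yn-1-yl]oxirane | C[Si](C)(C)C#CC[C@H]1CO1 | intermediate (not isolated)
15 | (3S)-6-(trimethylsilyl)hex-1-en-5-yn-3-ol | O[C@H](C=C)CC#C[Si](C)(C)C | intermediate (not isolated)
16 | (3S)-hex-1-en-5-yn-3-ol | O[C@H](C=C)CC#C | intermediate
17 | (3S)-3-[(triethylsilyl)oxy]hex-1-en-5-yne | CC[Si](CC)(CC)O[C@H](C=C)CC#C | intermediate
18 | dimethyl{(1E,4S)-2-methyl-4-[(triethylsilyl)oxy]hexa-1,5-dien-1-yl}alumane | C[Al](C)/C=C(\C)C[C@@H](C=C)O[Si](CC)(CC)CC | intermediate (not isolated)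
19 | lithium butyl(dimethyl){(1E,4S)-2-methyl-4-[(triethylsilyl)oxy]hexa-1,5-dien-1-yl}aluminate | [Li+].CCCC[Al-](C)(C)/C=C(\C)C[C@@H](C=C)O[Si](CC)(CC)CC | intermediate (not isolated)
20 | (3E,6S)-4-methyl-6-[(triethylsilyl)oxy]octa-3,7-dien-1-ol | OCC/C=C(\C)C[C@@H](C=C)O[Si](CC)(CC)CC | intermediate
21 | (3S,5E)-8-iodo-5-methyl-3-[(triethylsilyl)oxy]octa-1,5-diene | ICC/C=C(\C)C[C@@H](C=C)O[Si](CC)(CC)CC | intermediate
22 | {(3E,6S)-4-methyl-6-[(triethylsilyl)oxy]octa-3,7-dien-1-yl}zinc iodide | I[Zn]CC/C=C(\C)C[C@@H](C=C)O[Si](CC)(CC)CC | intermediate (not isolated)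
23 | [(2E,6E,9S)-1,1-dimethoxy-7-methyl-9-[(triethylsilyl)oxy]undeca-2,6,10-trien-3-yl]methyl (2Z)-2-{[(tert-butyldimethylsilyl)oxy]methyl}but-2-enoate | COC(OC)/C=C(/COC(=O)/C(=C\C)CO[Si](C)(C)C(C)(C)C)CC/C=C(\C)C[C@@H](C=C)O[Si](CC)(CC)CC | intermediate
24 | [(2E,6E,9S)-9-hydroxy-7-methyl-1-oxoundeca-2,6,10-trien-3-yl]methyl (2Z)-2-{[(tert-butyldimethylsilyl)oxy]methyl}but-2-enoate | O=C/C=C(/COC(=O)/C(=C\C)CO[Si](C)(C)C(C)(C)C)CC/C=C(\C)C[C@@H](C=C)O | intermediate
25 | (3S,5E,9E)-9-[({(2Z)-2-{[(tert-butyldimethylsilyl)oxy]methyl}but-2-enoyl}oxy)methyl]-5-methyl-11-oxoundeca-1,5,9-trien-3-yl 2-(bromomethyl)prop-2-enoate | O=C/C=C(/COC(=O)/C(=C\C)CO[Si](C)(C)C(C)(C)C)CC/C=C(\C)C[C@@H](C=C)OC(=O)C(=C)CBr | intermediate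
26 | [(2E,6E)-8-[(2S)-4-(bromomethyl)-5-oxo-2,5-dihydrofuran-2-yl]-7-methyl-1-oxoocta-2,6-dien-3-yl]methyl (2Z)-2-{[(tert-butyldimethylsilyl)oxy]methyl}but-2-enoate | O=C/C=C(/COC(=O)/C(=C\C)CO[Si](C)(C)C(C)(C)C)CC/C=C(\C)C[C@@H]1OC(=O)C(CBr)=C1 | intermediate
27 | allylchromium dichloride of 26 (CrCl2 on C13 in place of bromine) | O=C/C=C(/COC(=O)/C(=C\C)CO[Si](C)(C)C(C)(C)C)CC/C=C(\C)C[C@@H]1OC(=O)C(C[Cr](Cl)Cl)=C1 | intermediate (not isolated)
28 | [(3aS,4R,5E,9E,11aS)-4-hydroxy-10-methyl-3-methylidene-2-oxo-2,3,3a,4,7,8,11,11a-octahydrocyclodeca[b]furan-6-yl]methyl (2Z)-2-{[(tert-butyldimethylsilyl)oxy]methyl}but-2-enoate | C=C1C(=O)O[C@H]2C/C(C)=C/CC/C(COC(=O)/C(=C\C)CO[Si](C)(C)C(C)(C)C)=C\[C@@H](O)[C@H]12 | intermediate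
29 | [(3aS,4R,5E,9E,11aS)-4-hydroxy-10-methyl-3-methylidene-2-oxo-2,3,3a,4,7,8,11,11a-octahydrocyclodeca[b]furan-6-yl]methyl (2Z)-2-(hydroxymethyl)but-2-enoate | C=C1C(=O)O[C@H]2C/C(C)=C/CC/C(COC(=O)/C(=C\C)CO)=C\[C@@H](O)[C@H]12 | target

## Step count and risk

Total step count: 17. Longest linear sequence: 11 steps (steps 7–17, from 10 to 29).

**Key step (step 16).**
- What may go wrong: the strained ten-membered ring may close slowly, so the allylchromium species may react between molecules and give oligomers. The tether may also force a boat-like or open transition state, which would give poor facial selectivity at the aldehyde and the C6 epimer. The chromium alkoxide at C6 might open the lactone and move it to C6.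
- Fallback: it sets out from 26 and uses the cyclisation product even if it is the 6-epi alcohol F1. F1 is oxidised with Dess–Martin periodinane to the C6 ketone F2. F2 is reduced under reagent control with a Corey–Bakshi–Shibata oxazaborolidine and BH3·SMe2, the catalyst enantiomer chosen so that hydride adds to the Si face of the C6 carbonyl (priorities O > C7 > C5). This returns to the route at 28. The configuration at C6 is then set by the reagent in a separate reduction, not in the C–C bond formation; the C7 hydrogen of F2 is acidic, so both operations must stay free of base.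

**Step 15.**
- What may go wrong: the allylic bromide may deactivate the ruthenium carbene, and closure onto the 1,1-disubstituted electron-poor acrylate may be slow enough for cross-metathesis through the vinyl groups to compete.
- Fallback: it sets out from 25 and carries oxygen, not bromine, through the metathesis. The bromide is displaced by formate (HCO2Na, DMF; SN2 and SN2' give the same product) to give the 2-(formyloxymethyl)acrylate F3. Ring-closing metathesis gives the 3-(formyloxymethyl)butenolide F4. KHCO3 in methanol removes the formate selectively and gives the 3-(hydroxymethyl)butenolide F5. Corey–Kim bromination (NBS, Me2S) returns to the route at 26.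

**Step 12.**
- What may go wrong: zerovalent palladium may ionise the allylic ester of 9, or the alkenylpalladium intermediate may lose the β-acyloxy group to form an allene. Adventitious protonation of the zinc reagent would waste the longer fragment.
- Fallback: it sets out from 8 and 21 and changes the order of bond formation. The hydroxyl of 8 is deprotonated with MeMgCl and the alkoxide is coupled with zinc reagent 22 under the same palladium catalysis to give the 2-substituted allylic alcohol F6. Mitsunobu esterification of F6 with 5 returns to the route at 23.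

**Step 10.**
- What may go wrong: the aluminate may open the epoxide slowly, or butyl or methyl may be transferred in place of the alkenyl group.
- Fallback: it sets out from 17 through 18. Iodinolysis of the alkenylalane (I2, THF, −30 °C) gives the E-alkenyl iodide F7. Iodine–lithium exchange (t-BuLi, −78 °C) and opening of ethylene oxide by the alkenyllithium return to the route at 20.

**Step 1.**
- What may go wrong: the α-alumino enoate may lose its geometry through the allenolate while it waits for gaseous formaldehyde, and formaldehyde may oligomerise on the aluminium alkoxide.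
- Fallback: it sets out from 1 through 2. The vinylalane is quenched with iodine at low temperature to give methyl (2E)-2-iodobut-2-enoate F8. Stille coupling of F8 with (tributylstannyl)methanol (Pd(PPh3)4, toluene, 80 °C) replaces iodine by CH2OH with retention and returns to the route at 3.

## Further compounds

F1 | step 16 | C6 epimer of 28 (4S in the cyclodeca[b]furan numbering) | C=C1C(=O)O[C@H]2C/C(C)=C/CC/C(COC(=O)/C(=C\C)CO[Si](C)(C)C(C)(C)C)=C\[C@H](O)[C@H]12
F2 | step 16 | C6 ketone of 28 (4-oxo analogue) | C=C1C(=O)O[C@H]2C/C(C)=C/CC/C(COC(=O)/C(=C\C)CO[Si](C)(C)C(C)(C)C)=C\C(=O)[C@H]12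
F3 | step 15 | 2-(formyloxymethyl)prop-2-enoate analogue of 25 | O=C/C=C(/COC(=O)/C(=C\C)CO[Si](C)(C)C(C)(C)C)CC/C=C(\C)C[C@@H](C=C)OC(=O)C(=C)COC=O
F4 | step 15 | 3-(formyloxymethyl)butenolide analogue of 26 | O=C/C=C(/COC(=O)/C(=C\C)CO[Si](C)(C)C(C)(C)C)CC/C=C(\C)C[C@@H]1OC(=O)C(COC=O)=C1
F5 | step 15 | 3-(hydroxymethyl)butenolide analogue of 26 | O=C/C=C(/COC(=O)/C(=C\C)CO[Si](C)(C)C(C)(C)C)CC/C=C(\C)C[C@@H]1OC(=O)C(CO)=C1
F6 | step 12 | (2E,6E,9S)-2-(2,2-dimethoxyethylidene)-6-methyl-8-[(triethylsilyl)oxy]deca-5,9-dien-1-ol (C15 alcohol corresponding to 23) | COC(OC)/C=C(/CO)CC/C=C(\C)C[C@@H](C=C)O[Si](CC)(CC)CC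
F7 | step 10 | (1E,4S)-1-iodo-2-methyl-4-[(triethylsilyl)oxy]hexa-1,5-diene | I/C=C(\C)C[C@@H](C=C)O[Si](CC)(CC)CC
F8 | step 1 | methyl (2E)-2-iodobut-2-enoate | C/C=C(/I)C(=O)OC
A1 | alternative 1 | seco-diene for ring closure at C1=C10: trans-4,5-disubstituted 3-methylideneoxolan-2-one with a 2-methylprop-2-enyl group on C8 and the C6-hydroxy hepta-2,6-dienyl chain on C7, target configuration at C6, C7 and C8, side-chain ester as in 28 | C=C1C(=O)O[C@@H](CC(C)=C)[C@@H]1[C@H](O)/C=C(/COC(=O)/C(=C\C)CO[Si](C)(C)C(C)(C)C)CCC=C
A2 | alternative 2 | trans-1-ethenyl-3-{[(tert-butyldimethylsilyl)oxy]methyl}-6-(prop-1-en-2-yl)cyclohex-2-en-1-ol (ethenyl and propenyl groups trans) | C=C[C@@]1(O)C=C(CO[Si](C)(C)C(C)(C)C)CC[C@@H]1C(C)=C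
A3 | alternative 2 | (2E,6E)-3-{[(tert-butyldimethylsilyl)oxy]methyl}-7-methylcyclodeca-2,6-dien-1-one | O=C1CCC/C(C)=C/CC/C(CO[Si](C)(C)C(C)(C)C)=C\1
A4 | alternative 3 | seco-sulfone for closure at C2–C3: trans-4,5-disubstituted 3-methylideneoxolan-2-one with a (2E)-4-chloro-2-methylbut-2-enyl group on C8 and a C6-triethylsilyloxy chain ending in CH2SO2Ph at C3, target configuration at C6, C7 and C8, side-chain ester as in 28 | C=C1C(=O)O[C@@H](C/C(C)=C/CCl)[C@@H]1[C@H](O[Si](CC)(CC)CC)/C=C(/COC(=O)/C(=C\C)CO[Si](C)(C)C(C)(C)C)CS(=O)(=O)c1ccccc1
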